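**Plan**

- Numbering: ring A is the 1,3,5-trisubstituted phenol ring and ring B the 3,4,5-trioxygenated ring; the chain runs from C1 (benzylic CH2 on ring A) to C14 (carbinol carbon on ring B, R-configured), with the Z-alkene at C6=C7.
- Retrosynthetic cuts, in this order: C14-OH back to a C14 ketone; three ArO-H back to ArO-CH3; C6=C7 back to a C6≡C7 alkyne; the 22-membered ring at C2-C3, leaving a seco acid with a vinyl group (C1=C2) on ring A and a carboxyl group on C3; then C13-C14 (Grignard reagent plus nitrile), C7-C8 (acetylide plus dibromide), ring A-C1 (vinylation) and the O-ring A bond of the diaryl ether.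
- Forward order: diaryl ether (rings A and B joined), vinyl group, C3-C13 chain attached at C14, carboxyl group unveiled, ring closure at C2-C3, alkyne to Z-alkene, ether cleavage, ketone reduction.
- Enabling feature: the C1=C2 vinyl group conjugated to ring A accepts a C3 radical at C2 only, because the adduct radical at C1 is benzylic to ring A; the carboxyl group on C3 is a traceless radical source, and the C6≡C7 triple bond (the later Z-alkene) keeps that radical from cyclising or shifting a hydrogen.
- Stereochemistry: Z from syn semi-hydrogenation of the ring alkyne; (R) at C14 from catalyst-controlled asymmetric transfer hydrogenation of the ketone in the last step.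

Key step: step 7

**Route**

Step 1
Reactants: 1 4-hydroxy-3,5-dimethoxybenzonitrile; 2 (3-bromo-5-methoxyphenyl)boronic acid
Product: 3 4-(3-bromo-5-methoxyphenoxy)-3,5-dimethoxybenzonitrile
Conditions: Cu(OAc)2 (2 equiv), pyridine (5 equiv), 4 Å molecular sieves, CH2Cl2, dry air, 25 °C
Reagents that add atoms: none
Why: Chan-Lam oxidative O-arylation, in which the boronic acid transmetalates to a divalent copper phenoxide and reductive elimination from the trivalent copper aryl phenoxide forms the C-O bond at room temperature, a manifold that accepts phenols with two ortho substituents and leaves the aryl bromide and the nitrile untouched.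

Step 2
Reactants: 3 4-(3-bromo-5-methoxyphenoxy)-3,5-dimethoxybenzonitrile
Product: 4 4-(3-ethenyl-5-methoxyphenoxy)-3,5-dimethoxybenzonitrile
Conditions: vinylboronic acid pinacol ester (1.5 equiv), Pd(dppf)Cl2 (3 mol%), K2CO3 (3 equiv), 1,4-dioxane/H2O 4:1, 85 °C
Reagents that add atoms: vinylboronic acid pinacol ester, C=CB1OC(C)(C)C(C)(C)O1
Why: Suzuki-Miyaura vinylation, in which zerovalent palladium inserts into the only C-Br bond, the vinyl group is transferred from boron and reductive elimination installs C1=C2 on ring A, while the nitrile and the ethers are inert.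

Step 3
Reactants: 5 hex-5-yn-1-ol
Product: 6 tert-butyl(hex-5-yn-1-yloxy)dimethylsilane
Conditions: TBSCl (1.1 equiv), imidazole (2 equiv), CH2Cl2, 0 to 25 °C
Reagents that add atoms: tert-butyldimethylsilyl chloride (TBSCl), CC(C)(C)[Si](C)(C)Cl
Why: Standard imidazole-promoted silylation of a primary alcohol, needed so that the hydroxyl group survives the acetylide and Grignard steps.

Step 4
Reactants: 6 tert-butyl(hex-5-yn-1-yloxy)dimethylsilane; 7 1,6-dibromohexane
Product: 9 tert-butyl[(12-bromododec-5-yn-1-yl)oxy]dimethylsilane, via lithium acetylide 8 (not isolated)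
Conditions: n-BuLi (1.05 equiv), THF, −78 to 0 °C; then 7 (4 equiv), DMPU, 0 to 25 °C
Reagents that add atoms: none
Why: Acetylide alkylation, in which n-BuLi deprotonates the terminal alkyne and the lithium acetylide displaces one primary bromide of 7 by SN2, the excess of dibromide keeping double alkylation low; this sets the C7-C8 bond.

Step 5
Reactants: 4 4-(3-ethenyl-5-methoxyphenoxy)-3,5-dimethoxybenzonitrile; 9 tert-butyl[(12-bromododec-5-yn-1-yl)oxy]dimethylsilane
Product: 12 hydroxy ynone 1-[4-(3-ethenyl-5-methoxyphenoxy)-3,5-dimethoxyphenyl]-13-hydroxytridec-8-yn-1-one, via Grignard reagent 10 (not isolated), via magnesium ketimine 11 (not isolated)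
Conditions: 9 (1.4 equiv), Mg turnings, THF, 45 °C; then 4, CuBr·SMe2 (5 mol%), THF, 65 °C; then 2 M aq HCl, THF, 25 °C
Reagents that add atoms: water, O
Why: Grignard addition to an aryl nitrile, which stops at the N-magnesio ketimine so that no tertiary alcohol can form, followed by acid hydrolysis that unveils the C14 ketone and cleaves the primary silyl ether in the same operation; the styrene and the internal alkyne do not react with an alkyl Grignard reagent.

Step 6
Reactants: 12 hydroxy ynone
Product: 14 seco acid 13-[4-(3-ethenyl-5-methoxyphenoxy)-3,5-dimethoxyphenyl]-13-oxotridec-5-ynoic acid, via aldehyde 13 (not isolated)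
Conditions: TEMPO (20 mol%), PhI(OAc)2 (2.2 equiv), MeCN/H2O 1:1, 25 °C
Reagents that add atoms: water, O
Why: TEMPO/PhI(OAc)2 oxidation, in which the oxoammonium ion takes the primary alcohol to the aldehyde and its hydrate on to the acid, chlorine-free conditions under which the styrene, the alkyne, the aryl ketone and the electron-rich rings should not be attacked.

Step 7
Reactants: 14 seco acid
Product: 15 macrocyclic ynone (22-membered ring: ring A and ring B joined by the ether oxygen and by the chain C1H2-C5H2/C6≡C7/C8H2-C13H2/C14=O; three methyl ethers)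
Conditions: Ir[dF(CF3)ppy]2(dtbbpy)PF6 (2 mol%), K2HPO4 (1.2 equiv), H2O (20 equiv), degassed DMSO (2 mM), 450 nm LEDs, 25 °C
Reagents that add atoms: none
Why: Proposed new method: the excited trivalent iridium complex oxidises the carboxylate of 14, CO2 is lost, the nucleophilic primary radical at C3 adds to the unsubstituted terminus C2 of the vinyl group on ring A, and the benzylic C1 radical so formed is reduced by the divalent iridium species to a carbanion that water protonates, which closes a redox-neutral cycle with no stoichiometric hydrogen-atom donor able to quench the C3 radical before it finds the alkene. The closest known reaction types are the photoredox decarboxylative Giese macrocyclisation onto acrylamide acceptors and the intermolecular decarboxylative hydroalkylation of vinylarenes by radical addition and radical-polar crossover; new is their use together, an unstabilised primary radical closing a large ring onto a plain styrene. The 22-membered ring closes in the 22-endo-trig mode, because C1 and C2 both end up inside the ring. No stereocentre is formed. The step needs attack at C2 and not C1, which ring A secures by stabilising the adduct radical at C1, and it needs a C3 radical that survives until ring closure, which the C6-C7 triple bond secures: it is too close for anything but a 4-exo or 5-endo attack and, unlike the later Z-alkene, it holds the C8 hydrogens out of reach of a 1,6-hydrogen shift. DMSO, whose C-H bonds are poor donors towards alkyl radicals, and the 2 mM concentration should keep solvent quenching and intermolecular addition below the rate of cyclisation, and the aryl ketone, the aryl ethers and the alkyne are not touched by either oxidation state of the catalyst.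

Step 8
Reactants: 15 macrocyclic ynone
Product: 16 (6Z)-macrocyclic ketone (as 15 but with a cis C6=C7 double bond)
Conditions: H2 (1 atm), Pd/CaCO3 poisoned with Pb(OAc)2 (Lindlar catalyst), quinoline, EtOAc, 25 °C
Reagents that add atoms: none
Why: Lindlar semi-hydrogenation, in which syn addition of H2 on the poisoned palladium surface converts the ring alkyne into the Z-alkene and stops there, the 22-membered ring being large enough to hold a cis double bond without strain, while the aryl ketone and aryl ethers are not reduced.

Step 9
Reactants: 16 (6Z)-macrocyclic ketone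
Product: 18 (6Z)-triphenol ketone (as 16 but with three free phenols), via tris(dibromoboryl) ether 17 (not isolated)
Conditions: BBr3 (9 equiv), CH2Cl2, −78 to 0 °C; then H2O, 0 °C
Reagents that add atoms: none
Why: Lewis acid ether cleavage, in which BBr3 binds each methoxy oxygen and bromide attacks the methyl group by SN2 to give aryloxydibromoboranes that water hydrolyses to the phenols; the step is placed before the reduction so that no benzylic alcohol is exposed to the Lewis acid, and the isolated Z-alkene is a poor Lewis base at low temperature.

Step 10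
Reactants: 18 (6Z)-triphenol ketone
Product: 19 target CNP0316989.2, the (14R,6Z)-carbinol
Conditions: RuCl(p-cymene)[(R,R)-TsDPEN] (2 mol%), HCO2H/Et3N 5:2, DMF, 40 °C
Reagents that add atoms: none
Why: Noyori-Ikariya asymmetric transfer hydrogenation, in which the ruthenium hydride and the amine N-H of the (R,R)-TsDPEN complex deliver hydride and proton through a six-membered outer-sphere transition state with ring B under the p-cymene ligand (CH/π contact), so that hydride should add to the Si face of the C14 ketone and set the (R)-carbinol; isolated alkenes and phenols are not touched.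

**Compound list**

1 | 4-hydroxy-3,5-dimethoxybenzonitrile | N#Cc1cc(OC)c(O)c(OC)c1 | starting material
2 | (3-bromo-5-methoxyphenyl)boronic acid | OB(O)c1cc(Br)cc(OC)c1 | starting material
3 | 4-(3-bromo-5-methoxyphenoxy)-3,5-dimethoxybenzonitrile | N#Cc1cc(OC)c(Oc2cc(Br)cc(OC)c2)c(OC)c1 | intermediate
4 | 4-(3-ethenyl-5-methoxyphenoxy)-3,5-dimethoxybenzonitrile | N#Cc1cc(OC)c(Oc2cc(C=C)cc(OC)c2)c(OC)c1 | intermediate
5 | hex-5-yn-1-ol | OCCCCC#C | starting material
6 | tert-butyl(hex-5-yn-1-yloxy)dimethylsilane | C#CCCCCO[Si](C)(C)C(C)(C)C | intermediate
7 | 1,6-dibromohexane | BrCCCCCCBr | starting material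
8 | lithium acetylide of 6, [6-(tert-butyldimethylsilyloxy)hex-1-yn-1-yl]lithium | [Li]C#CCCCCO[Si](C)(C)C(C)(C)C | intermediate (not isolated)
9 | tert-butyl[(12-bromododec-5-yn-1-yl)oxy]dimethylsilane | BrCCCCCCC#CCCCCO[Si](C)(C)C(C)(C)C | intermediate
10 | Grignard reagent, [12-(tert-butyldimethylsilyloxy)dodec-7-yn-1-yl]magnesium bromide | Br[Mg]CCCCCCC#CCCCCO[Si](C)(C)C(C)(C)C | intermediate (not isolated)
11 | magnesium ketimine, N-bromomagnesio imine of 13-(tert-butyldimethylsilyloxy)-1-[4-(3-ethenyl-5-methoxyphenoxy)-3,5-dimethoxyphenyl]tridec-8-yn-1-one | C=Cc1cc(OC)cc(Oc2c(OC)cc(cc2OC)C(=N[Mg]Br)CCCCCCC#CCCCCO[Si](C)(C)C(C)(C)C)c1 | intermediate (not isolated)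
12 | hydroxy ynone, 1-[4-(3-ethenyl-5-methoxyphenoxy)-3,5-dimethoxyphenyl]-13-hydroxytridec-8-yn-1-one | C=Cc1cc(OC)cc(Oc2c(OC)cc(cc2OC)C(=O)CCCCCCC#CCCCCO)c1 | intermediate
13 | aldehyde, 13-[4-(3-ethenyl-5-methoxyphenoxy)-3,5-dimethoxyphenyl]-13-oxotridec-5-ynal | C=Cc1cc(OC)cc(Oc2c(OC)cc(cc2OC)C(=O)CCCCCCC#CCCCC=O)c1 | intermediate (not isolated)
14 | seco acid, 13-[4-(3-ethenyl-5-methoxyphenoxy)-3,5-dimethoxyphenyl]-13-oxotridec-5-ynoic acid | C=Cc1cc(OC)cc(Oc2c(OC)cc(cc2OC)C(=O)CCCCCCC#CCCCC(=O)O)c1 | intermediate
15 | macrocyclic ynone: 22-membered ring of ring A (in the ring through positions 1 and 3, OMe at position 5), the ether oxygen, ring B (in the ring through positions 4 and 1, OMe at positions 3 and 5) and the chain C1H2 to C5H2, C6≡C7, C8H2 to C13H2, C14=O | COc1cc2cc(c1)Oc1c(OC)cc(cc1OC)C(=O)CCCCCCC#CCCCCC2 | intermediate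
16 | (6Z)-macrocyclic ketone: as 15 with a cis C6=C7 double bond in place of the triple bond | COc1cc2cc(c1)Oc1c(OC)cc(cc1OC)C(=O)CCCCCC/C=C\CCCCC2 | intermediate
17 | tris(dibromoboryl) ether of 18: the three phenol oxygens each carry a BBr2 group | BrB(Br)Oc1cc2cc(c1)Oc1c(OB(Br)Br)cc(cc1OB(Br)Br)C(=O)CCCCCC/C=C\CCCCC2 | intermediate (not isolated)
18 | (6Z)-triphenol ketone: as 16 with three free phenols | Oc1cc2cc(c1)Oc1c(O)cc(cc1O)C(=O)CCCCCC/C=C\CCCCC2 | intermediate
19 | CNP0316989.2, the (14R,6Z)-macrocyclic triphenol carbinol | Oc1cc2cc(c1)Oc1c(O)cc(cc1O)[C@H](O)CCCCCC/C=C\CCCCC2 | target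

**Step count and risks**

Total step count: 10. Longest linear sequence: 8 steps (steps 1, 2, 5, 6, 7, 8, 9, 10 from compound 1; equally steps 3 to 10 from compound 5).

Steps most likely to fail:

1. Step 7 (key step, proposed new method). The 22-membered ring closure onto an unactivated styrene is slow, so the C3 radical may be consumed by hydrogen abstraction from the medium or by intermolecular addition before it reaches C2; oxidation of the unactivated primary carboxylate may also be sluggish. The fallback closes the same ring by olefin metathesis at C6=C7; it sets out from 3 and comes back to the route at 16. Hepta-1,6-diene (excess) is monohydroborated with 9-BBN to 9-(hept-6-en-1-yl)-9-borabicyclo[3.3.1]nonane F1. B-alkyl Suzuki-Miyaura coupling of this borane with bromide 3 (Pd(dppf)Cl2, K3PO4, THF/H2O, 65 °C) should give 4-[3-(hept-6-en-1-yl)-5-methoxyphenoxy]-3,5-dimethoxybenzonitrile F2. Oct-7-en-1-ylmagnesium bromide F3 (from 8-bromooct-1-ene and Mg) adds to the nitrile to give the magnesium ketimine F4, which 2 M aq HCl hydrolyses to the dienyl ketone 1-{4-[3-(hept-6-en-1-yl)-5-methoxyphenoxy]-3,5-dimethoxyphenyl}non-8-en-1-one F5. Z-selective ring-closing metathesis of this diene with the cyclometalated ruthenium nitrate catalyst of the Grubbs type, Ru(NO3)(cyclometalated N-adamantyl-N′-mesityl-imidazolin-2-ylidene)(=CH-C6H4-2-OiPr), at 5 mM in 1,2-dichloroethane at 40 °C under static vacuum, should expel ethene and give 16 directly, so that step 8 is not needed.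

2. Step 9. HBr formed during the Lewis-acid cleavage may add to the alkene or isomerise it from Z to E, and cleavage of the two hindered methyl ethers flanking the diaryl ether oxygen may stall. The fallback inverts the last two operations and changes the mechanism of ether cleavage; it sets out from 16 and comes back at 19. Ketone 16 is reduced first under the conditions of step 10 to the (14R,6Z)-carbinol tri-O-methyl ether F6. The three methyl ethers are then removed by thiolate SN2 dealkylation (NaSEt in excess, DMF, 140 °C), acid-free conditions under which the benzylic carbinol is held as its alkoxide and cannot ionise and the alkene cannot take up HBr.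

3. Step 1. The doubly ortho-substituted, electron-poor phenol may couple slowly, so that protodeboronation and homocoupling of the boronic acid take over. The fallback replaces the oxidative coupling by an Ullmann-type etherification; it sets out from 1 and comes back at 3. Phenol 1 is coupled with 1-bromo-3-iodo-5-methoxybenzene (CuI 10 mol%, picolinic acid 20 mol%, K3PO4, DMSO, 90 °C), the phenoxide displacing iodide selectively over bromide. This fallback makes no compound beyond those already listed (F0).

**Further compounds**

F1 | step 7 | 9-(hept-6-en-1-yl)-9-borabicyclo[3.3.1]nonane | C=CCCCCCB1C2CCCC1CCC2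
F2 | step 7 | 4-[3-(hept-6-en-1-yl)-5-methoxyphenoxy]-3,5-dimethoxybenzonitrile | N#Cc1cc(OC)c(Oc2cc(CCCCCC=C)cc(OC)c2)c(OC)c1
F3 | step 7 | oct-7-en-1-ylmagnesium bromide | C=CCCCCCC[Mg]Br
F4 | step 7 | magnesium ketimine, N-bromomagnesio imine of F5 | C=CCCCCCCC(=N[Mg]Br)c1cc(OC)c(Oc2cc(CCCCCC=C)cc(OC)c2)c(OC)c1
F5 | step 7 | 1-{4-[3-(hept-6-en-1-yl)-5-methoxyphenoxy]-3,5-dimethoxyphenyl}non-8-en-1-one | C=CCCCCCCC(=O)c1cc(OC)c(Oc2cc(CCCCCC=C)cc(OC)c2)c(OC)c1
F6 | step 9 | (14R,6Z)-carbinol tri-O-methyl ether (19 with its three phenols as methyl ethers) | COc1cc2cc(c1)Oc1c(OC)cc(cc1OC)[C@H](O)CCCCCC/C=C\CCCCC2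
F0 | step 1 | none | none
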